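## Retrosynthetic overview

1. The target is an unsymmetrical 2,2'-methylenebisphenol built from two gigantol units. No ring is formed in the route: all four benzene rings are bought, and the last step is a double O-debenzylation.
2. Key disconnection: the ArB–CH2–ArA bond. It is made by a proposed boron-templated ortho,ortho'-coupling of the ring B salicyl alcohol 12 with the ring A phenol 8.
3. Both halves come from one bibenzyl MOM ether 7. Ring B: directed ortho-metalation/formylation between OMOM and OMe, MOM removal, reduction. Ring A: MOM removal only.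
4. 7 comes from Horner–Wadsworth–Emmons olefination of phosphonate 3 (from O-benzylvanillyl alcohol 1) with MOM-protected 3-hydroxy-5-methoxybenzaldehyde 5, then alkene-selective hydrogenation.

Assumption: the target SMILES contains no stereocentre or other stereogenic element, so the compound is achiral and "single enantiomer" needs no stereocontrol; the problem is regiocontrol of the CH2 bridge (ring A: bridge carbon flanked by OH and the ethylene chain, para to OMe; ring B: bridge carbon between OH and OMe, para to the chain).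

## Route

Step 1
Reactants: 1 [4-(benzyloxy)-3-methoxyphenyl]methanol
Product: 2 1-(benzyloxy)-4-(chloromethyl)-2-methoxybenzene
Conditions: SOCl2, CH2Cl2, 0 °C to rt
Reagents that add atoms: thionyl chloride, ClS(Cl)=O
Why: Deoxychlorination through the chlorosulfite (SNi/SN1) is fast for this electron-rich benzylic alcohol and leaves the aryl benzyl ether intact.

Step 2
Reactants: 2 1-(benzyloxy)-4-(chloromethyl)-2-methoxybenzene
Product: 3 diethyl {[4-(benzyloxy)-3-methoxyphenyl]methyl}phosphonate
Conditions: P(OEt)3 (neat), 130 °C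
Reagents that add atoms: triethyl phosphite, CCOP(OCC)OCC
Why: Michaelis–Arbuzov reaction: phosphorus displaces the benzylic chloride and the chloride then dealkylates the phosphonium ion to give the phosphonate.

Step 3
Reactants: 4 3-hydroxy-5-methoxybenzaldehyde
Product: 5 3-methoxy-5-(methoxymethoxy)benzaldehyde
Conditions: MOMCl, K2CO3, acetone, rt
Reagents that add atoms: chloromethyl methyl ether, COCCl
Why: Williamson-type O-alkylation of the potassium phenoxide with the reactive α-chloro ether installs the MOM group that later directs the metalation, and the aldehyde is inert.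

Step 4
Reactants: 3 diethyl {[4-(benzyloxy)-3-methoxyphenyl]methyl}phosphonate; 5 3-methoxy-5-(methoxymethoxy)benzaldehyde
Product: 6 (E)-1-(benzyloxy)-2-methoxy-4-{2-[3-methoxy-5-(methoxymethoxy)phenyl]ethenyl}benzene
Conditions: KOt-Bu, THF, 0 °C to rt
Reagents that add atoms: none
Why: Horner–Wadsworth–Emmons olefination of the benzylic phosphonate carbanion with the aromatic aldehyde gives the (E)-stilbene selectively, and the alkene geometry is erased in the next step.

Step 5
Reactants: 6 (E)-1-(benzyloxy)-2-methoxy-4-{2-[3-methoxy-5-(methoxymethoxy)phenyl]ethenyl}benzene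
Product: 7 1-(benzyloxy)-2-methoxy-4-{2-[3-methoxy-5-(methoxymethoxy)phenyl]ethyl}benzene
Conditions: H2 (1 atm), 10% Pd/C, Ph2S (0.01 equiv), EtOAc, rt
Reagents that add atoms: none
Why: Sulfide-poisoned Pd/C hydrogenation reduces the disubstituted alkene but is too deactivated to hydrogenolyse the aryl benzyl ether, and the MOM acetal is stable at neutral pH.

Step 6
Reactants: 7 1-(benzyloxy)-2-methoxy-4-{2-[3-methoxy-5-(methoxymethoxy)phenyl]ethyl}benzene
Product: 8 3-{2-[4-(benzyloxy)-3-methoxyphenyl]ethyl}-5-methoxyphenol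
Conditions: HCl, MeOH, 50 °C
Reagents that add atoms: none
Why: Acid-catalysed transacetalisation of the MOM acetal to methanol frees the ring A phenol, while benzyl and methyl ethers are stable to methanolic HCl.

Step 7
Reactants: 7 1-(benzyloxy)-2-methoxy-4-{2-[3-methoxy-5-(methoxymethoxy)phenyl]ethyl}benzene
Product: 10 4-{2-[4-(benzyloxy)-3-methoxyphenyl]ethyl}-2-methoxy-6-(methoxymethoxy)benzaldehyde, via aryllithium 9 (not isolated)
Conditions: n-BuLi, TMEDA, THF, 0 °C; DMF, −78 °C to rt; H2O
Reagents that add atoms: N,N-dimethylformamide, CN(C)C=O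
Why: Directed ortho-metalation: the C–H between OMOM and OMe is flanked by two coordinating oxygens and is by far the most acidic ring position, and formylation of the aryllithium with DMF fixes the ring B pattern (carbon between the two oxygens, para to the chain).

Step 8
Reactants: 10 4-{2-[4-(benzyloxy)-3-methoxyphenyl]ethyl}-2-methoxy-6-(methoxymethoxy)benzaldehyde
Product: 11 4-{2-[4-(benzyloxy)-3-methoxyphenyl]ethyl}-2-hydroxy-6-methoxybenzaldehyde
Conditions: 3 M aq. HCl, THF, 50 °C
Reagents that add atoms: none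
Why: Acidic hydrolysis of the MOM acetal, favoured by the hydrogen-bonded salicylaldehyde product, leaves the benzyl and methyl ethers untouched.

Step 9
Reactants: 11 4-{2-[4-(benzyloxy)-3-methoxyphenyl]ethyl}-2-hydroxy-6-methoxybenzaldehyde
Product: 12 5-{2-[4-(benzyloxy)-3-methoxyphenyl]ethyl}-2-(hydroxymethyl)-3-methoxyphenol
Conditions: NaBH4, THF/MeOH, 0 °C; aq. NaH2PO4/Na2HPO4 (pH 7) work-up; used at once
Reagents that add atoms: none
Why: Borohydride reduction of the aldehyde gives the salicyl alcohol, and the buffered neutral work-up with immediate use avoids acid-triggered ortho-quinone methide formation from this electron-rich benzylic alcohol.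

Step 10
Reactants: 12 5-{2-[4-(benzyloxy)-3-methoxyphenyl]ethyl}-2-(hydroxymethyl)-3-methoxyphenol; 8 3-{2-[4-(benzyloxy)-3-methoxyphenyl]ethyl}-5-methoxyphenol
Product: 15 5-{2-[4-(benzyloxy)-3-methoxyphenyl]ethyl}-2-({2-{2-[4-(benzyloxy)-3-methoxyphenyl]ethyl}-6-hydroxy-4-methoxyphenyl}methyl)-3-methoxyphenol, via mixed borate 13 (not isolated), via dioxaborocinol 14 (not isolated)
Conditions: B(OMe)3 (1.0 equiv), PhMe, 5 Å MS, 60 °C; then (PhO)2P(O)OH (5 mol %), 80 °C; then H2O/MeOH, rt
Reagents that add atoms: none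
Why: Proposed new method: transesterification of B(OMe)3 with the 1,3-diol unit of 12 and the single OH of 8 gives mixed borate 13 (the chelate effect places one salicyl unit and one aryloxy group on each boron); acid-assisted heterolysis of the benzylic C–O bond, stabilised by the ortho O–B and ortho OMe groups, gives a boron-bound ortho-quinone methide/benzyl cation and turns the former benzylic oxygen into a B–O(−) donor that frees the lone pair of the ring A aryloxy oxygen; the ring A ortho carbon C2 of 8 (para to OMe, the more nucleophilic of the two ortho sites, while the para position cannot reach) attacks through an eight-membered cyclic transition state to give dioxaborocinol 14, which is hydrolysed to 15 on work-up, the boron being carried only in 13 and 14; the closest known reaction types are the arylboronic-acid-templated ortho-hydroxyalkylation of phenols with aldehydes, the use of 2-aryl-4H-1,3,2-benzodioxaborins as ortho-quinone methide precursors, and Friedel–Crafts benzylation of phenols by ortho-quinone methides.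

Step 11
Reactants: 15 5-{2-[4-(benzyloxy)-3-methoxyphenyl]ethyl}-2-({2-{2-[4-(benzyloxy)-3-methoxyphenyl]ethyl}-6-hydroxy-4-methoxyphenyl}methyl)-3-methoxyphenol
Product: 16 5-[2-(4-hydroxy-3-methoxyphenyl)ethyl]-2-({6-hydroxy-2-[2-(4-hydroxy-3-methoxyphenyl)ethyl]-4-methoxyphenyl}methyl)-3-methoxyphenol
Conditions: H2 (1 atm), 10% Pd/C, EtOAc/MeOH, rt
Reagents that add atoms: none
Why: Heterogeneous hydrogenolysis of the two aryl benzyl ethers frees the guaiacyl phenols while the diarylmethane, methyl ethers and free phenols are inert, and the product has no stereocentre.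

## Compound list

1 | [4-(benzyloxy)-3-methoxyphenyl]methanol (O-benzylvanillyl alcohol) | COc1cc(CO)ccc1OCc1ccccc1 | starting material
2 | 1-(benzyloxy)-4-(chloromethyl)-2-methoxybenzene | COc1cc(CCl)ccc1OCc1ccccc1 | intermediate
3 | diethyl {[4-(benzyloxy)-3-methoxyphenyl]methyl}phosphonate | CCOP(=O)(Cc1ccc(OCc2ccccc2)c(OC)c1)OCC | intermediate
4 | 3-hydroxy-5-methoxybenzaldehyde | COc1cc(O)cc(C=O)c1 | starting material
5 | 3-methoxy-5-(methoxymethoxy)benzaldehyde | COCOc1cc(OC)cc(C=O)c1 | intermediate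
6 | (E)-1-(benzyloxy)-2-methoxy-4-{2-[3-methoxy-5-(methoxymethoxy)phenyl]ethenyl}benzene | COCOc1cc(OC)cc(/C=C/c2ccc(OCc3ccccc3)c(OC)c2)c1 | intermediate
7 | 1-(benzyloxy)-2-methoxy-4-{2-[3-methoxy-5-(methoxymethoxy)phenyl]ethyl}benzene | COCOc1cc(OC)cc(CCc2ccc(OCc3ccccc3)c(OC)c2)c1 | intermediate
8 | 3-{2-[4-(benzyloxy)-3-methoxyphenyl]ethyl}-5-methoxyphenol (4'-O-benzylgigantol) | COc1cc(O)cc(CCc2ccc(OCc3ccccc3)c(OC)c2)c1 | intermediate
9 | {4-{2-[4-(benzyloxy)-3-methoxyphenyl]ethyl}-2-methoxy-6-(methoxymethoxy)phenyl}lithium (lithium on the carbon between OMe and OMOM) | [Li]c1c(OC)cc(CCc2ccc(OCc3ccccc3)c(OC)c2)cc1OCOC | intermediate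
10 | 4-{2-[4-(benzyloxy)-3-methoxyphenyl]ethyl}-2-methoxy-6-(methoxymethoxy)benzaldehyde | O=Cc1c(OC)cc(CCc2ccc(OCc3ccccc3)c(OC)c2)cc1OCOC | intermediate
11 | 4-{2-[4-(benzyloxy)-3-methoxyphenyl]ethyl}-2-hydroxy-6-methoxybenzaldehyde | O=Cc1c(OC)cc(CCc2ccc(OCc3ccccc3)c(OC)c2)cc1O | intermediate
12 | 5-{2-[4-(benzyloxy)-3-methoxyphenyl]ethyl}-2-(hydroxymethyl)-3-methoxyphenol | OCc1c(OC)cc(CCc2ccc(OCc3ccccc3)c(OC)c2)cc1O | intermediate
13 | 7-{2-[4-(benzyloxy)-3-methoxyphenyl]ethyl}-2-(3-{2-[4-(benzyloxy)-3-methoxyphenyl]ethyl}-5-methoxyphenoxy)-5-methoxy-4H-1,3,2-benzodioxaborine (mixed borate of 12 and 8) | COc1cc(CCc2ccc(OCc3ccccc3)c(OC)c2)cc2OB(Oc3cc(OC)cc(CCc4ccc(OCc5ccccc5)c(OC)c4)c3)OCc12 | intermediate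
14 | 3,11-bis{2-[4-(benzyloxy)-3-methoxyphenyl]ethyl}-1,9-dimethoxy-12H-dibenzo[d,g][1,3,2]dioxaborocin-6-ol (cyclic borate of 15) | OB1Oc2cc(CCc3ccc(OCc4ccccc4)c(OC)c3)cc(OC)c2Cc2c(CCc3ccc(OCc4ccccc4)c(OC)c3)cc(OC)cc2O1 | intermediate
15 | 5-{2-[4-(benzyloxy)-3-methoxyphenyl]ethyl}-2-({2-{2-[4-(benzyloxy)-3-methoxyphenyl]ethyl}-6-hydroxy-4-methoxyphenyl}methyl)-3-methoxyphenol | COc1cc(O)c(Cc2c(O)cc(CCc3ccc(OCc4ccccc4)c(OC)c3)cc2OC)c(CCc2ccc(OCc3ccccc3)c(OC)c2)c1 | intermediate
16 | 5-[2-(4-hydroxy-3-methoxyphenyl)ethyl]-2-({6-hydroxy-2-[2-(4-hydroxy-3-methoxyphenyl)ethyl]-4-methoxyphenyl}methyl)-3-methoxyphenol (CNP0079001.0, achiral) | COc1cc(O)c(Cc2c(O)cc(CCc3ccc(O)c(OC)c3)cc2OC)c(CCc2ccc(O)c(OC)c2)c1 | target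

## Step count and risk

Total step count: 11. Longest linear sequence: 9 steps (steps 1, 2, 4, 5, 7, 8, 9, 10, 11 from compound 1).

Three steps most likely to fail:

**Step 10 (proposed boron-templated coupling).** Risks are borate ester scrambling leading to self-condensation of 12, untemplated para attack on free 8, and attack at the other ortho carbon of ring A (C6 of 8, between OH and OMe), which would give a separable regioisomer. The fallback uses known chemistry only; it sets out from 8 and comes back to the route at 15. Phenol 8 is ortho-formylated with MgCl2, Et3N and paraformaldehyde in MeCN at reflux (magnesium-phenoxide-directed formylation, preferring the ortho carbon para to OMe) to give 2-{2-[4-(benzyloxy)-3-methoxyphenyl]ethyl}-6-hydroxy-4-methoxybenzaldehyde F1. Protection with MOMCl and NaH in DMF at 0 °C gives 2-{2-[4-(benzyloxy)-3-methoxyphenyl]ethyl}-4-methoxy-6-(methoxymethoxy)benzaldehyde F2. Aryllithium 9, generated from 7 exactly as in step 7, is added to F2 in THF at −78 °C to give racemic {2-{2-[4-(benzyloxy)-3-methoxyphenyl]ethyl}-4-methoxy-6-(methoxymethoxy)phenyl}{4-{2-[4-(benzyloxy)-3-methoxyphenyl]ethyl}-2-methoxy-6-(methoxymethoxy)phenyl}methanol F3. Ionic hydrogenation with Et3SiH and CF3CO2H (2 equiv) in CH2Cl2 at −40 °C removes the benzhydrylic hydroxyl, destroying the only stereocentre, and gives the bis-MOM diarylmethane 1-(benzyloxy)-4-{2-[4-({2-{2-[4-(benzyloxy)-3-methoxyphenyl]ethyl}-4-methoxy-6-(methoxymethoxy)phenyl}methyl)-3-methoxy-5-(methoxymethoxy)phenyl]ethyl}-2-methoxybenzene F4. HCl in MeOH at 50 °C removes both MOM groups and gives 15.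

**Step 7 (ortho-metalation of 7 with n-BuLi).** Risks are competing deprotonation next to the benzyl ether oxygen (Wittig rearrangement) or on the guaiacyl ring. The fallback changes the directing group, the substrate and the end of the sequence; it sets out from 8 and comes back to the route at 12, bypassing 10 and 11. Phenol 8 is carbamoylated with ClC(O)NEt2 and NaH in THF to give 3-{2-[4-(benzyloxy)-3-methoxyphenyl]ethyl}-5-methoxyphenyl N,N-diethylcarbamate F5. The carbamate, the strongest oxygen directing group, is lithiated with s-BuLi and TMEDA in THF at −78 °C, where the benzyl ether is inert, to give the aryllithium 2-[(diethylcarbamoyl)oxy]-4-{2-[4-(benzyloxy)-3-methoxyphenyl]ethyl}-6-methoxyphenyllithium F6. Quenching with DMF at −78 °C, before any anionic Fries rearrangement, gives 5-{2-[4-(benzyloxy)-3-methoxyphenyl]ethyl}-2-formyl-3-methoxyphenyl N,N-diethylcarbamate F7. LiAlH4 in THF at 0 °C, with aq. KNaC4H4O6 work-up, reduces the aldehyde and cleaves the carbamate in one operation to give 12.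

**Step 5 (alkene hydrogenation with retention of the benzyl ether).** The risk is partial hydrogenolysis of the aryl benzyl ether, or a stalled reduction on the poisoned catalyst. The fallback gives up chemoselectivity; it sets out from 6 and comes back to the route at 7. Stilbene 6 is fully hydrogenated with H2 and unpoisoned 10% Pd/C in EtOAc/MeOH, which saturates the alkene and removes the benzyl group, to give 2-methoxy-4-{2-[3-methoxy-5-(methoxymethoxy)phenyl]ethyl}phenol F8. Its only free phenol is re-benzylated with BnBr and K2CO3 in DMF to give 7.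

## Further compounds

F1 | step 10 | 2-{2-[4-(benzyloxy)-3-methoxyphenyl]ethyl}-6-hydroxy-4-methoxybenzaldehyde | O=Cc1c(O)cc(OC)cc1CCc1ccc(OCc2ccccc2)c(OC)c1
F2 | step 10 | 2-{2-[4-(benzyloxy)-3-methoxyphenyl]ethyl}-4-methoxy-6-(methoxymethoxy)benzaldehyde | O=Cc1c(OCOC)cc(OC)cc1CCc1ccc(OCc2ccccc2)c(OC)c1
F3 | step 10 | racemic {2-{2-[4-(benzyloxy)-3-methoxyphenyl]ethyl}-4-methoxy-6-(methoxymethoxy)phenyl}{4-{2-[4-(benzyloxy)-3-methoxyphenyl]ethyl}-2-methoxy-6-(methoxymethoxy)phenyl}methanol | COCOc1cc(OC)cc(CCc2ccc(OCc3ccccc3)c(OC)c2)c1C(O)c1c(OC)cc(CCc2ccc(OCc3ccccc3)c(OC)c2)cc1OCOC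
F4 | step 10 | 1-(benzyloxy)-4-{2-[4-({2-{2-[4-(benzyloxy)-3-methoxyphenyl]ethyl}-4-methoxy-6-(methoxymethoxy)phenyl}methyl)-3-methoxy-5-(methoxymethoxy)phenyl]ethyl}-2-methoxybenzene (bis-MOM ether of 15) | COCOc1cc(OC)cc(CCc2ccc(OCc3ccccc3)c(OC)c2)c1Cc1c(OC)cc(CCc2ccc(OCc3ccccc3)c(OC)c2)cc1OCOC
F5 | step 7 | 3-{2-[4-(benzyloxy)-3-methoxyphenyl]ethyl}-5-methoxyphenyl N,N-diethylcarbamate | CCN(CC)C(=O)Oc1cc(OC)cc(CCc2ccc(OCc3ccccc3)c(OC)c2)c1
F6 | step 7 | 2-[(diethylcarbamoyl)oxy]-4-{2-[4-(benzyloxy)-3-methoxyphenyl]ethyl}-6-methoxyphenyllithium | [Li]c1c(OC)cc(CCc2ccc(OCc3ccccc3)c(OC)c2)cc1OC(=O)N(CC)CC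
F7 | step 7 | 5-{2-[4-(benzyloxy)-3-methoxyphenyl]ethyl}-2-formyl-3-methoxyphenyl N,N-diethylcarbamate | O=Cc1c(OC)cc(CCc2ccc(OCc3ccccc3)c(OC)c2)cc1OC(=O)N(CC)CC
F8 | step 5 | 2-methoxy-4-{2-[3-methoxy-5-(methoxymethoxy)phenyl]ethyl}phenol | COCOc1cc(OC)cc(CCc2ccc(O)c(OC)c2)c1
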